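The cyclohexenone ring (C1 ketone, C2 OAc, C3 CH3, C4 OH, C5 H2, C6 alkylidene) is cut at C1–C2 and C5–C6. The plan exploits that ketone C1 is flanked by two enone arms, C2=C3 and C6=C7. Written in deconjugated form (C3–C4 alkene, later epoxide; C7 methylidene), the ring is a cyclohexene, a Diels–Alder retron. An iminium-catalysed endo [4+2] joins (1E)-1-acetoxy-2-methylbutadiene to an enantiopure 4-methylidene-2-enal that already bears the angelate. It forms both bonds, delivers the acetate and sets C2, which relays its configuration to C4 by anti-epoxidation. Excision of the formyl activator, base-triggered double conjugation and cross-metathesis finish the synthesis.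

Key step: step 5

Numbering used: ring C1–C6 as above; side chain C7 (exocyclic alkene carbon, bears CH3), C8 (angelate carbinol), C9–C11 (prenyl).
Assumption: the prenyl terminus is carried as an allyl group until ozone and dimethyldioxirane have been used, because a trisubstituted prenyl alkene would not survive them. Compounds 3 and 6 are taken as catalogue compounds.

Step 1
Reactants: 1 (2E)-2-methylbut-2-enal (tiglaldehyde)
Product: 2 (1E)-2-methylbuta-1,3-dien-1-yl acetate
Conditions: isopropenyl acetate, p-TsOH (cat.), Cu(OAc)2 (cat.), reflux, acetone distilled off; fractional distillation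
Reagents that add atoms: isopropenyl acetate, CC(=C)OC(C)=O
Why: Acid-catalysed enol-ester exchange (dienol acetate formation) is driven by removal of acetone and should favour the (1E)-dienyl acetate, in which OAc lies away from the vinyl group; no stereocentre is formed.

Step 2
Reactants: 3 2-bromoprop-2-enal (2-bromoacrolein); 4 allyltributylstannane
Product: 5 (3S)-2-bromohexa-1,5-dien-3-ol
Conditions: (S)-BINOL (10 mol %), Ti(OiPr)4 (10 mol %), 4 Å MS, CH2Cl2, −20 °C; aq. NaHCO3
Reagents that add atoms: none
Why: Keck asymmetric allylation, in which the (S)-BINOL–titanium Lewis acid exposes one carbonyl face to the allylstannane, should set the carbinol (future C8) as S and leave the vinyl bromide untouched.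

Step 3
Reactants: 5 (3S)-2-bromohexa-1,5-dien-3-ol; 6 2-[(1E)-3,3-diethoxyprop-1-en-1-yl]-4,4,5,5-tetramethyl-1,3,2-dioxaborolane
Product: 7 (4S,6E)-8,8-diethoxy-5-methylideneocta-1,6-dien-4-ol
Conditions: Pd(dppf)Cl2 (3 mol %), K2CO3, THF/H2O, 50 °C
Reagents that add atoms: none
Why: Suzuki–Miyaura sp2–sp2 coupling keeps the E geometry of the alkenylboronate, leaves the stereocentre untouched, and tolerates the free allylic alcohol, which unlike an allylic ester cannot ionise to a π-allyl complex.

Step 4
Reactants: 7 (4S,6E)-8,8-diethoxy-5-methylideneocta-1,6-dien-4-ol; 8 angelic acid [(2Z)-2-methylbut-2-enoic acid]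
Product: 10 (4S,6E)-5-methylidene-8-oxoocta-1,6-dien-4-yl (2Z)-2-methylbut-2-enoate, via diethyl acetal angelate 9 (not isolated)
Conditions: 8, 2,4,6-Cl3C6H2COCl, Et3N, toluene, rt; then 7, 70 °C; then 1 M HCl, THF, rt
Reagents that add atoms: water, O
Why: Yamaguchi-type mixed-anhydride esterification without a nucleophilic catalyst avoids the addition–elimination path from angelate to tiglate and keeps the C8–O bond (retention), and the conjugated acetal is then hydrolysed by dilute acid in the same operation.

Step 5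
Reactants: 10 (4S,6E)-5-methylidene-8-oxoocta-1,6-dien-4-yl (2Z)-2-methylbut-2-enoate; 2 (1E)-2-methylbuta-1,3-dien-1-yl acetate
Product: 11 (1R,5S,6R)-6-formyl-2-methyl-5-{(3S)-3-[(2Z)-2-methylbut-2-enoyloxy]hexa-1,5-dien-2-yl}cyclohex-2-en-1-yl acetate
Conditions: (5S)-5-benzyl-2,2,3-trimethylimidazolidin-4-one·HCl (20 mol %), 2 (3 equiv), CH3NO2/H2O 95:5, 0 °C → rt
Reagents that add atoms: none
Why: The secondary amine condenses with the formyl group of 10 to an (E)-iminium ion whose lowered LUMO lets the α,β-alkene react with diene 2 in a concerted, asynchronous cycloaddition (organocatalytic asymmetric Diels–Alder reaction of an enal with a 1-acyloxydiene), and hydrolysis releases 11 and the catalyst. The six-membered carbocycle closes intermolecularly in the [π4s+π2s] mode, the CH2 terminus of the diene (future C5) bonding to the iminium β-carbon (future C6) and the acetoxy-bearing terminus (future C2) to the α-carbon (future C1). The "ortho" regiochemistry (formyl next to OAc) rests on the acetoxy donor and on sterics, since only the CH2 terminus can reach the branched β-carbon, and this should outweigh the opposing weak bias of the diene methyl group; attack at the α,β bond rather than the methylidene follows from direct iminium activation and from the quaternary centre the alternative would require. The benzyl group of the (5S)-catalyst shields one face of the iminium ion, so the diene adds to the Si face of the α-carbon, which fixes future C1 as R and future C6 as S, with formyl and side chain trans because 10 is E. The endo rule places the outside OAc of the (1E)-diene cis to formyl and so fixes future C2 as R, the only new centre needed later. The step needs facial and endo selectivity together, because an exo adduct from the same face carries the opposite C2 configuration; any (1Z)-2 cannot reach a reactive s-cis conformation and stays behind.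

Step 6
Reactants: 11 (1R,5S,6R)-6-formyl-2-methyl-5-{(3S)-3-[(2Z)-2-methylbut-2-enoyloxy]hexa-1,5-dien-2-yl}cyclohex-2-en-1-yl acetate
Product: 12 (1S,5R)-6-{[(tert-butyldimethylsilyl)oxy]methylidene}-2-methyl-5-{(3S)-3-[(2Z)-2-methylbut-2-enoyloxy]hexa-1,5-dien-2-yl}cyclohex-2-en-1-yl acetate (E/Z mixture at the enol ether, inconsequential)
Conditions: TBSOTf, Et3N, CH2Cl2, −78 → 0 °C
Reagents that add atoms: tert-butyldimethylsilyl triflate, CC(C)(C)[Si](C)(C)OS(=O)(=O)C(F)(F)F
Why: Soft enolisation (silyl triflate/amine silyl enol ether formation) removes the only α-hydrogen of the aldehyde without a free enolate, so β-elimination of the neighbouring acetate is avoided; the formyl-bearing stereocentre is deleted on purpose.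

Step 7
Reactants: 12 (1S,5R)-6-{[(tert-butyldimethylsilyl)oxy]methylidene}-2-methyl-5-{(3S)-3-[(2Z)-2-methylbut-2-enoyloxy]hexa-1,5-dien-2-yl}cyclohex-2-en-1-yl acetate
Product: 13 (1S,5R)-2-methyl-6-oxo-5-{(3S)-3-[(2Z)-2-methylbut-2-enoyloxy]hexa-1,5-dien-2-yl}cyclohex-2-en-1-yl acetate
Conditions: O3 (1 equiv, Sudan Red 7B end point), CH2Cl2, −78 °C; then Me2S
Reagents that add atoms: ozone, [O-][O+]=O
Why: Ozonolysis with reductive work-up, dosed to an indicator end point, cleaves the silyl enol ether as the most electron-rich of the five C=C bonds (the others are acyloxy-deactivated, monosubstituted or ester-conjugated) and gives the C1 ketone under neutral conditions that leave both β,γ-alkenes in place.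

Step 8
Reactants: 13 (1S,5R)-2-methyl-6-oxo-5-{(3S)-3-[(2Z)-2-methylbut-2-enoyloxy]hexa-1,5-dien-2-yl}cyclohex-2-en-1-yl acetate
Product: 14 (1R,2S,4R,6R)-1-methyl-3-oxo-4-{(3S)-3-[(2Z)-2-methylbut-2-enoyloxy]hexa-1,5-dien-2-yl}-7-oxabicyclo[4.1.0]heptan-2-yl acetate
Conditions: dimethyldioxirane (1.05 equiv), acetone, −20 → 0 °C
Reagents that add atoms: dimethyldioxirane, CC1(C)OO1
Why: Electrophilic epoxidation with neutral dimethyldioxirane should pick the trisubstituted ring alkene over the 1,1-disubstituted methylidene and the terminal allyl group and approach anti to the pseudoaxial acetate on future C2, which sets future C4 as R by 1,3-relay.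

Step 9
Reactants: 14 (1R,2S,4R,6R)-1-methyl-3-oxo-4-{(3S)-3-[(2Z)-2-methylbut-2-enoyloxy]hexa-1,5-dien-2-yl}-7-oxabicyclo[4.1.0]heptan-2-yl acetate
Product: 16 (2E,3S)-2-[(5R)-3-(acetyloxy)-5-hydroxy-4-methyl-2-oxocyclohex-3-en-1-ylidene]hex-5-en-3-yl (2Z)-2-methylbut-2-enoate, via deconjugated hydroxy enone 15 (not isolated)
Conditions: DBU (0.3 equiv), CH2Cl2, 0 °C → rt
Reagents that add atoms: none
Why: Base-catalysed isomerisation of a doubly β,γ-functionalised ketone, in which E1cB opening of the β,γ-epoxide from C2–H gives the γ-hydroxy enone with the C4–O bond untouched (4R kept) and the methylidene moves into conjugation through the C6 dienolate (isopulegone-to-pulegone type shift), protonation via the rotamer that keeps branched C8 away from the C1 oxygen giving the more stable E-alkene.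

Step 10
Reactants: 16 (2E,3S)-2-[(5R)-3-(acetyloxy)-5-hydroxy-4-methyl-2-oxocyclohex-3-en-1-ylidene]hex-5-en-3-yl (2Z)-2-methylbut-2-enoate
Product: 17 (2E,3S)-2-[(5R)-3-(acetyloxy)-5-hydroxy-4-methyl-2-oxocyclohex-3-en-1-ylidene]-6-methylhept-5-en-3-yl (2Z)-2-methylbut-2-enoate (target)
Conditions: Hoveyda–Grubbs II catalyst (5 mol %), 2-methylbut-2-ene (excess), CH2Cl2, 40 °C, sealed tube
Reagents that add atoms: 2-methylbut-2-ene, CC=C(C)C
Why: Olefin cross-metathesis of the only terminal alkene with excess 2-methylbut-2-ene installs the isopropylidene terminus with loss of propene, while the tetrasubstituted and ester-conjugated alkenes are inert to the ruthenium carbene and no stereocentre is touched.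

Compound list
1 | (2E)-2-methylbut-2-enal (tiglaldehyde) | C/C=C(\C)C=O | starting material
2 | (1E)-2-methylbuta-1,3-dien-1-yl acetate | CC(=O)O/C=C(C)/C=C | intermediate
3 | 2-bromoprop-2-enal | C=C(Br)C=O | starting material
4 | allyltributylstannane | C=CC[Sn](CCCC)(CCCC)CCCC | starting material
5 | (3S)-2-bromohexa-1,5-dien-3-ol | O[C@@H](CC=C)C(Br)=C | intermediate
6 | 2-[(1E)-3,3-diethoxyprop-1-en-1-yl]-4,4,5,5-tetramethyl-1,3,2-dioxaborolane | CCOC(OCC)/C=C/B1OC(C)(C)C(C)(C)O1 | starting material
7 | (4S,6E)-8,8-diethoxy-5-methylideneocta-1,6-dien-4-ol | O[C@@H](CC=C)C(=C)/C=C/C(OCC)OCC | intermediate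
8 | angelic acid, (2Z)-2-methylbut-2-enoic acid | C/C=C(/C)C(=O)O | starting material
9 | (4S,6E)-8,8-diethoxy-5-methylideneocta-1,6-dien-4-yl (2Z)-2-methylbut-2-enoate | C/C=C(/C)C(=O)O[C@@H](CC=C)C(=C)/C=C/C(OCC)OCC | intermediate
10 | (4S,6E)-5-methylidene-8-oxoocta-1,6-dien-4-yl (2Z)-2-methylbut-2-enoate | C/C=C(/C)C(=O)O[C@@H](CC=C)C(=C)/C=C/C=O | intermediate
11 | (1R,5S,6R)-6-formyl-2-methyl-5-{(3S)-3-[(2Z)-2-methylbut-2-enoyloxy]hexa-1,5-dien-2-yl}cyclohex-2-en-1-yl acetate | C/C=C(/C)C(=O)O[C@@H](CC=C)C(=C)[C@H]1CC=C(C)[C@H](OC(C)=O)[C@@H]1C=O | intermediate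
12 | (1S,5R)-6-{[(tert-butyldimethylsilyl)oxy]methylidene}-2-methyl-5-{(3S)-3-[(2Z)-2-methylbut-2-enoyloxy]hexa-1,5-dien-2-yl}cyclohex-2-en-1-yl acetate (enol ether E/Z mixture) | C/C=C(/C)C(=O)O[C@@H](CC=C)C(=C)[C@H]1CC=C(C)[C@H](OC(C)=O)C1=CO[Si](C)(C)C(C)(C)C | intermediate
13 | (1S,5R)-2-methyl-6-oxo-5-{(3S)-3-[(2Z)-2-methylbut-2-enoyloxy]hexa-1,5-dien-2-yl}cyclohex-2-en-1-yl acetate | C/C=C(/C)C(=O)O[C@@H](CC=C)C(=C)[C@H]1CC=C(C)[C@H](OC(C)=O)C1=O | intermediate
14 | (1R,2S,4R,6R)-1-methyl-3-oxo-4-{(3S)-3-[(2Z)-2-methylbut-2-enoyloxy]hexa-1,5-dien-2-yl}-7-oxabicyclo[4.1.0]heptan-2-yl acetate | C/C=C(/C)C(=O)O[C@@H](CC=C)C(=C)[C@H]1C[C@H]2O[C@@]2(C)[C@H](OC(C)=O)C1=O | intermediate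
15 | (3S)-2-[(1R,5R)-3-(acetyloxy)-5-hydroxy-4-methyl-2-oxocyclohex-3-en-1-yl]hexa-1,5-dien-3-yl (2Z)-2-methylbut-2-enoate | C/C=C(/C)C(=O)O[C@@H](CC=C)C(=C)[C@H]1C[C@@H](O)C(C)=C(OC(C)=O)C1=O | intermediate
16 | (2E,3S)-2-[(5R)-3-(acetyloxy)-5-hydroxy-4-methyl-2-oxocyclohex-3-en-1-ylidene]hex-5-en-3-yl (2Z)-2-methylbut-2-enoate | C/C=C(/C)C(=O)O[C@@H](CC=C)/C(C)=C1\C[C@@H](O)C(C)=C(OC(C)=O)C1=O | intermediate
17 | (2E,3S)-2-[(5R)-3-(acetyloxy)-5-hydroxy-4-methyl-2-oxocyclohex-3-en-1-ylidene]-6-methylhept-5-en-3-yl (2Z)-2-methylbut-2-enoate | C/C=C(/C)C(=O)O[C@@H](CC=C(C)C)/C(C)=C1\C[C@@H](O)C(C)=C(OC(C)=O)C1=O | target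

Total steps: 10. Longest linear sequence: 9 steps (steps 2 to 10: 3 → 5 → 7 → 10 → 11 → 12 → 13 → 14 → 16 → 17).

Steps most likely to fail

Step 5. The cycloaddition at the β-branched enal bond may be slow. Addition may occur at the methylidene bond instead, acetic acid may be lost through the enamine of the adduct, and endo and facial selection may be incomplete. The fallback gives up catalyst control, uses a stronger diene, and sets out from 10 and 1. Tiglaldehyde 1 is silylated (TBSOTf, Et3N) to (1E)-1-[(tert-butyldimethylsilyl)oxy]-2-methylbuta-1,3-diene F1. A Me2AlCl-promoted Diels–Alder reaction of F1 with 10 at −78 °C gives the silyl ether adduct F2. Because 10 is enantiopure, the two endo adducts are diastereomers and are separated by chromatography. HF·pyridine then frees the hydroxy aldehyde F3, and Ac2O/pyridine brings the sequence back to the route at 11.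

Step 9. Vinylogous enolisation of the new γ-hydroxy enone may continue, with drift towards the 1,4-diketone and aromatisation. Acetyl may be transferred intermolecularly from the enol acetate to the alkoxide, and protonation of the dienolate may select E incompletely. The fallback separates the two events and masks the carbinol; it sets out from 14. Et3N on silica opens only the epoxide, and 15 is isolated. TESCl/imidazole gives the deconjugated triethylsilyl ether F4, which cannot tautomerise to a diketone. DBU in toluene then moves the methylidene into conjugation to give the conjugated triethylsilyl ether F5. Any Z isomer is separated and re-equilibrated under the same conditions. HF·pyridine returns to the route at 16.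

Step 7. Ozone may also attack the ring alkene or the methylidene once the enol ether is consumed. The fallback replaces the direct cleavage by oxidation and glycol-type cleavage; it sets out from 12. Rubottom oxidation with one equivalent of dimethyldioxirane at −40 °C touches only the enol ether and, after silyl migration, gives the α-silyloxy aldehyde F6. HF·pyridine gives the α-hydroxy aldehyde F7, and NaIO4 in aqueous THF cleaves it to return to the route at 13.

Further compounds
F1 | step 5 | (1E)-1-[(tert-butyldimethylsilyl)oxy]-2-methylbuta-1,3-diene | CC(C)(C)[Si](C)(C)O/C=C(C)/C=C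
F2 | step 5 | (3S)-2-[(1S,5R,6R)-5-[(tert-butyldimethylsilyl)oxy]-6-formyl-4-methylcyclohex-3-en-1-yl]hexa-1,5-dien-3-yl (2Z)-2-methylbut-2-enoate | C/C=C(/C)C(=O)O[C@@H](CC=C)C(=C)[C@H]1CC=C(C)[C@H](O[Si](C)(C)C(C)(C)C)[C@@H]1C=O
F3 | step 5 | (3S)-2-[(1S,5R,6R)-6-formyl-5-hydroxy-4-methylcyclohex-3-en-1-yl]hexa-1,5-dien-3-yl (2Z)-2-methylbut-2-enoate | C/C=C(/C)C(=O)O[C@@H](CC=C)C(=C)[C@H]1CC=C(C)[C@H](O)[C@@H]1C=O
F4 | step 9 | (3S)-2-[(1R,5R)-3-(acetyloxy)-4-methyl-2-oxo-5-(triethylsilyloxy)cyclohex-3-en-1-yl]hexa-1,5-dien-3-yl (2Z)-2-methylbut-2-enoate | C/C=C(/C)C(=O)O[C@@H](CC=C)C(=C)[C@H]1C[C@@H](O[Si](CC)(CC)CC)C(C)=C(OC(C)=O)C1=O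
F5 | step 9 | (2E,3S)-2-[(5R)-3-(acetyloxy)-4-methyl-2-oxo-5-(triethylsilyloxy)cyclohex-3-en-1-ylidene]hex-5-en-3-yl (2Z)-2-methylbut-2-enoate | C/C=C(/C)C(=O)O[C@@H](CC=C)/C(C)=C1\C[C@@H](O[Si](CC)(CC)CC)C(C)=C(OC(C)=O)C1=O
F6 | step 7 | α-silyloxy aldehyde: 12 with the enol ether carbon pair turned into C(OTBS)(CHO), epimer mixture at that carbon, other centres as in 12 | C/C=C(/C)C(=O)O[C@@H](CC=C)C(=C)[C@H]1CC=C(C)[C@H](OC(C)=O)C1(O[Si](C)(C)C(C)(C)C)C=O
F7 | step 7 | α-hydroxy aldehyde: F6 without the silyl group, epimer mixture at the carbinol carbon | C/C=C(/C)C(=O)O[C@@H](CC=C)C(=C)[C@H]1CC=C(C)[C@H](OC(C)=O)C1(O)C=O
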